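The route rests on disconnecting the bond between C1 of the syringyl ring and C7′ of the furofuran (3,7-dioxabicyclo[3.3.0]octane) core. C7′ is flanked by the ring oxygen and the bridgehead C8′, so at the acetal oxidation level it can ionise to a bicyclic oxocarbenium ion. A syringylzinc reagent should add on the convex face of the cis-fused bicycle, which in one operation joins the two fragments and sets the last stereocentre, C7′, with the aryl group exo. The precursor is an anomeric phenylsulfonyl acetal that already carries the guaiacyl ring and the complete, silyl-protected threo-guaiacylglycerol β-aryl ether arm but no third arene; global desilylation then gives the target.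

Key step: step 13

Remarks:
- Lignan numbering is used: C7–C9 on the guaiacyl side of the furofuran, C7′–C9′ on the syringyl side, C7″–C9″ in the glycerol chain.
- TBS = tert-butyldimethylsilyl. Ar* = 4-{[(4S,5S)-2,2-di-tert-butyl-4-(4-TBSO-3-methoxyphenyl)-1,3,2-dioxasilinan-5-yl]oxy}-3-methoxyphenyl, that is, ring B carrying the protected side chain.
- Compounds 1, 2, 4, 11, 12 and 22 are taken as catalogue chemicals.
- The sense of induction in steps 2 and 6 is assigned by analogy with the established models for these reaction types.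

Step 1
Reactants: 1 4-bromo-2-methoxyphenol; 2 (R)-4-benzyl-3-(chloroacetyl)oxazolidin-2-one
Product: 3 (R)-4-benzyl-3-[(4-bromo-2-methoxyphenoxy)acetyl]oxazolidin-2-one
Conditions: K2CO3, NaI (cat.), acetone, 45 °C
Reagents that add atoms: none
Why: Williamson etherification, in which the phenoxide displaces chloride from the activated α-chloro imide (SN2) faster than it attacks the imide carbonyl; no stereocentre is formed.

Step 2
Reactants: 3 (R)-4-benzyl-3-[(4-bromo-2-methoxyphenoxy)acetyl]oxazolidin-2-one; 4 4-[(tert-butyldimethylsilyl)oxy]-3-methoxybenzaldehyde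
Product: 6 (R)-4-benzyl-3-[(2R,3S)-2-(4-bromo-2-methoxyphenoxy)-3-hydroxy-3-(4-TBSO-3-methoxyphenyl)propanoyl]oxazolidin-2-one, via boron enolate 5 (not isolated)
Conditions: Bu2BOTf, iPr2NEt, CH2Cl2, 0 °C; then 4, −78 → 0 °C; pH 7 buffer, MeOH, aq. H2O2, 0 °C
Reagents that add atoms: none
Why: Evans syn glycolate aldol, in which the Z-boron enolate reacts through a Zimmerman–Traxler chair on the face opposite the benzyl group of the (R)-auxiliary, which should set C8″ and C7″ together as the syn (2R,3S) adduct, the threo (7″S,8″S) array of the target.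

Step 3
Reactants: 6 syn aldol adduct
Product: 7 (1S,2S)-2-(4-bromo-2-methoxyphenoxy)-1-(4-TBSO-3-methoxyphenyl)propane-1,3-diol
Conditions: LiBH4, MeOH (1 equiv), THF, 0 °C
Reagents that add atoms: none
Why: Reductive cleavage of the N-acyloxazolidinone by borohydride gives the primary alcohol and releases the auxiliary without touching the two stereocentres, the aryl silyl ether or the aryl bromide.

Step 4
Reactants: 7 threo diol
Product: 8 (4S,5S)-5-(4-bromo-2-methoxyphenoxy)-2,2-di-tert-butyl-4-(4-TBSO-3-methoxyphenyl)-1,3,2-dioxasilinane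
Conditions: tBu2Si(OTf)2, 2,6-lutidine, CH2Cl2, 0 °C
Reagents that add atoms: di-tert-butylsilyl bis(trifluoromethanesulfonate), CC(C)(C)[Si](OS(=O)(=O)C(F)(F)F)(OS(=O)(=O)C(F)(F)F)C(C)(C)C
Why: Silylene formation on the 1,3-diol gives the six-membered dioxasilinane, a fluoride-labile protecting group that should withstand organolithium, hydride and mild acid in the following steps.

Step 5
Reactants: 8 silylene-protected aryl bromide
Product: 10 Ar*–CHO (4-{[(4S,5S)-2,2-di-tert-butyl-4-(4-TBSO-3-methoxyphenyl)-1,3,2-dioxasilinan-5-yl]oxy}-3-methoxybenzaldehyde), via aryllithium 9 (not isolated)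
Conditions: n-BuLi, THF, −78 °C; then DMF, −78 → −20 °C; sat. aq. NH4Cl
Reagents that add atoms: N,N-dimethylformamide, CN(C)C=O
Why: Bromine–lithium exchange followed by formylation of the aryllithium with DMF converts the bromide into the ring B aldehyde; no stereocentre is involved and no acidic proton is present.

Step 6
Reactants: 11 furan-2(5H)-one; 12 potassium trifluoro(vinyl)borate
Product: 13 (R)-4-vinyldihydrofuran-2(3H)-one
Conditions: [Rh(cod)2]BF4 (3 mol %), (R)-BINAP (3.3 mol %), toluene/H2O 20:1, 100 °C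
Reagents that add atoms: none
Why: Rhodium-catalysed asymmetric 1,4-addition (Hayashi–Miyaura type) of the vinyl group to the butenolide, in which the (R)-BINAP complex should select the enantioface that gives the (R)-lactone and thereby sets C8′ of the target.

Step 7
Reactants: 13 (R)-4-vinyldihydrofuran-2(3H)-one; 10 Ar*–CHO
Product: 15 (3R,4S)-3-[Ar*(hydroxy)methyl]-4-vinyldihydrofuran-2(3H)-one (both carbinol epimers), via lithium enolate 14 (not isolated)
Conditions: LiN(iPr)2 (LDA), THF, −78 °C; then 10, −78 °C; sat. aq. NH4Cl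
Reagents that add atoms: none
Why: Aldol addition of the lactone lithium enolate takes place anti to the β-vinyl group, which sets C8 trans to C8′ on the lactone (cis in the later bicycle), while the carbinol centre C7 forms as a mixture that the SN1 closure of step 9 makes irrelevant.

Step 8
Reactants: 15 trans aldol lactone
Product: 16 (2S,3S)-2-[Ar*(hydroxy)methyl]-3-vinylbutane-1,4-diol (both carbinol epimers)
Conditions: LiBH4, THF, 0 °C → rt
Reagents that add atoms: none
Why: Borohydride reduction of the lactone gives the two primary alcohols (C9 and C9′) and leaves the silyl groups, the alkene and all stereocentres untouched.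

Step 9
Reactants: 16 triol
Product: 17 [(2R,3S,4S)-2-Ar*-4-vinyltetrahydrofuran-3-yl]methanol
Conditions: camphor-10-sulfonic acid (10 mol %), CH2Cl2, 0 °C
Reagents that add atoms: none
Why: Acid-catalysed SN1 cycloetherification, in which the p-alkoxybenzylic cation at C7 is trapped by the C9′ hydroxyl in a five-membered closure (the C9 hydroxyl could only give an oxetane) and both carbinol epimers should converge on the 2,3-trans tetrahydrofuran, which sets C7 as R with the aryl group anti to the C8 hydroxymethyl group.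

Step 10
Reactants: 17 vinyl tetrahydrofuran
Product: 20 (1S,5S,6R)-6-Ar*-3,7-dioxabicyclo[3.3.0]octan-2-ol (both C2 epimers), via ozonide 18 (not isolated), via hydroxy aldehyde 19 (not isolated)
Conditions: O3, CH2Cl2, −78 °C (Sudan Red 7B end point); then PPh3, −78 °C → rt
Reagents that add atoms: ozone, [O-][O+]=O
Why: Ozonolysis with reductive work-up cleaves the terminal alkene to the C7′ aldehyde, which is cis to the C9 hydroxymethyl group and closes to the cis-fused lactol, and the indicator end point should spare the electron-rich arenes.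

Step 11
Reactants: 20 bicyclic lactol
Product: 21 (1S,5S,6R)-6-Ar*-2-(phenylsulfonyl)-3,7-dioxabicyclo[3.3.0]octane (both C2 epimers)
Conditions: PhSO2H, CaCl2, CH2Cl2, rt
Reagents that add atoms: benzenesulfinic acid, O=S(O)c1ccccc1
Why: Exchange of the lactol hydroxyl for benzenesulfinate through the oxocarbenium ion (Ley anomeric sulfone formation) gives a storable donor whose anomeric configuration is inconsequential.

Step 12
Reactants: 22 4-bromo-2,6-dimethoxyphenol
Product: 23 (4-bromo-2,6-dimethoxyphenoxy)(tert-butyl)dimethylsilane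
Conditions: TBSCl, imidazole, DMF, rt
Reagents that add atoms: tert-butyldimethylsilyl chloride, CC(C)(C)[Si](C)(C)Cl
Why: Standard silylation of the phenol masks the acidic proton before metalation and uses the same fluoride-labile group as the rest of the molecule.

Step 13
Reactants: 21 anomeric sulfone; 23 silyl-protected 4-bromosyringol
Product: 26 (1S,2R,5S,6R)-6-Ar*-2-(4-TBSO-3,5-dimethoxyphenyl)-3,7-dioxabicyclo[3.3.0]octane, via Grignard reagent 24 (not isolated), via arylzinc bromide 25 (not isolated)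
Conditions: 23 (3 equiv), Mg, THF, 50 °C; ZnBr2 (3.3 equiv), THF, 0 °C → rt; then 21, THF, rt; sat. aq. NH4Cl
Reagents that add atoms: none
Why: ZnBr2 and MgBr2 assist departure of benzenesulfinate from the anomeric sulfone to give the bicyclic oxocarbenium ion O=C7′, which is captured by the arylzinc bromide at the aryl carbon para to the silyloxy group, so that the C1(syringyl)–C7′ bond forms intermolecularly. The closest known reaction type is the substitution of 2-(phenylsulfonyl) cyclic ethers by aryl Grignard reagents in the presence of ZnBr2 (Ley sulfone chemistry), the non-carbohydrate counterpart of C-aryl glycoside synthesis. No ring is closed. The new stereocentre C7′ is controlled by the substrate: the cis-fused ring that contains C9′ covers the concave face of the cation, so the aryl group should enter on the convex face, trans to the C8′–C9′ bond, which gives the exo (7′R) aryl group, and both sulfone epimers converge on the same cation. The step needs chemoselective ionisation at the acetal carbon in the presence of the benzylic C7–O and C7″–O bonds and three silyl groups, which the far greater lability of an α-sulfonyl ether towards mild Lewis acids and the non-basic, non-reducing arylzinc reagent should secure. Regiochemistry on the syringyl ring follows from the position of bromine in 23.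

Step 14
Reactants: 26 tris-silylated furofuran
Product: 27 (1S,2S)-2-{4-[(1S,2R,5S,6R)-2-(4-hydroxy-3,5-dimethoxyphenyl)-3,7-dioxabicyclo[3.3.0]octan-6-yl]-2-methoxyphenoxy}-1-(4-hydroxy-3-methoxyphenyl)propane-1,3-diol (CNP0255927.3)
Conditions: Bu4NF, AcOH, THF, 0 °C → rt
Reagents that add atoms: none
Why: Fluoride-mediated global desilylation cleaves both aryl silyl ethers and the silylene in one operation, and the acetic acid buffer keeps the phenoxides from opening the benzylic ethers, so no stereocentre should be disturbed.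

Compound list
1 | 4-bromo-2-methoxyphenol | COc1cc(Br)ccc1O | starting material
2 | (R)-4-benzyl-3-(chloroacetyl)oxazolidin-2-one | O=C(CCl)N1C(=O)OC[C@H]1Cc1ccccc1 | starting material
3 | (R)-4-benzyl-3-[(4-bromo-2-methoxyphenoxy)acetyl]oxazolidin-2-one | COc1cc(Br)ccc1OCC(=O)N1C(=O)OC[C@H]1Cc1ccccc1 | intermediate
4 | 4-[(tert-butyldimethylsilyl)oxy]-3-methoxybenzaldehyde | COc1cc(C=O)ccc1O[Si](C)(C)C(C)(C)C | starting material
5 | (Z)-O-dibutylboryl enolate of imide 3 | COc1cc(Br)ccc1O/C=C(\OB(CCCC)CCCC)N1C(=O)OC[C@H]1Cc1ccccc1 | intermediate (not isolated)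
6 | (R)-4-benzyl-3-[(2R,3S)-2-(4-bromo-2-methoxyphenoxy)-3-hydroxy-3-(4-TBSO-3-methoxyphenyl)propanoyl]oxazolidin-2-one | COc1cc([C@H](O)[C@H](C(=O)N2C(=O)OC[C@H]2Cc2ccccc2)Oc2ccc(Br)cc2OC)ccc1O[Si](C)(C)C(C)(C)C | intermediate
7 | (1S,2S)-2-(4-bromo-2-methoxyphenoxy)-1-(4-TBSO-3-methoxyphenyl)propane-1,3-diol | COc1cc([C@H](O)[C@H](CO)Oc2ccc(Br)cc2OC)ccc1O[Si](C)(C)C(C)(C)C | intermediate
8 | (4S,5S)-5-(4-bromo-2-methoxyphenoxy)-2,2-di-tert-butyl-4-(4-TBSO-3-methoxyphenyl)-1,3,2-dioxasilinane | Brc1ccc(O[C@H]2CO[Si](C(C)(C)C)(C(C)(C)C)O[C@H]2c3ccc(O[Si](C)(C)C(C)(C)C)c(OC)c3)c(OC)c1 | intermediate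
9 | aryllithium derived from 8 (lithium in place of bromine) | [Li]c1ccc(O[C@H]2CO[Si](C(C)(C)C)(C(C)(C)C)O[C@H]2c3ccc(O[Si](C)(C)C(C)(C)C)c(OC)c3)c(OC)c1 | intermediate (not isolated)
10 | Ar*–CHO, 4-{[(4S,5S)-2,2-di-tert-butyl-4-(4-TBSO-3-methoxyphenyl)-1,3,2-dioxasilinan-5-yl]oxy}-3-methoxybenzaldehyde | O=Cc1ccc(O[C@H]2CO[Si](C(C)(C)C)(C(C)(C)C)O[C@H]2c3ccc(O[Si](C)(C)C(C)(C)C)c(OC)c3)c(OC)c1 | intermediate
11 | furan-2(5H)-one | O=C1OCC=C1 | starting material
12 | potassium trifluoro(vinyl)borate | [K+].C=C[B-](F)(F)F | starting material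
13 | (R)-4-vinyldihydrofuran-2(3H)-one | O=C1C[C@H](C=C)CO1 | intermediate
14 | lithium enolate of lactone 13 | [Li]OC1=C[C@H](C=C)CO1 | intermediate (not isolated)
15 | (3R,4S)-3-[Ar*(hydroxy)methyl]-4-vinyldihydrofuran-2(3H)-one, both carbinol epimers | O=C1OC[C@@H](C=C)[C@@H]1C(O)c1ccc(O[C@H]2CO[Si](C(C)(C)C)(C(C)(C)C)O[C@H]2c3ccc(O[Si](C)(C)C(C)(C)C)c(OC)c3)c(OC)c1 | intermediate
16 | (2S,3S)-2-[Ar*(hydroxy)methyl]-3-vinylbutane-1,4-diol, both carbinol epimers | OC[C@@H](C=C)[C@@H](CO)C(O)c1ccc(O[C@H]2CO[Si](C(C)(C)C)(C(C)(C)C)O[C@H]2c3ccc(O[Si](C)(C)C(C)(C)C)c(OC)c3)c(OC)c1 | intermediate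
17 | [(2R,3S,4S)-2-Ar*-4-vinyltetrahydrofuran-3-yl]methanol | COc1cc(ccc1O[C@H]2CO[Si](C(C)(C)C)(C(C)(C)C)O[C@H]2c3ccc(O[Si](C)(C)C(C)(C)C)c(OC)c3)[C@@H]4OC[C@@H](C=C)[C@H]4CO | intermediate
18 | [(2R,3S,4S)-2-Ar*-4-(1,2,4-trioxolan-3-yl)tetrahydrofuran-3-yl]methanol (ozonide) | COc1cc(ccc1O[C@H]2CO[Si](C(C)(C)C)(C(C)(C)C)O[C@H]2c3ccc(O[Si](C)(C)C(C)(C)C)c(OC)c3)[C@@H]4OC[C@@H](C5OCOO5)[C@H]4CO | intermediate (not isolated)
19 | (3S,4S,5R)-5-Ar*-4-(hydroxymethyl)tetrahydrofuran-3-carbaldehyde | COc1cc(ccc1O[C@H]2CO[Si](C(C)(C)C)(C(C)(C)C)O[C@H]2c3ccc(O[Si](C)(C)C(C)(C)C)c(OC)c3)[C@@H]4OC[C@@H](C=O)[C@H]4CO | intermediate (not isolated)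
20 | (1S,5S,6R)-6-Ar*-3,7-dioxabicyclo[3.3.0]octan-2-ol, both C2 epimers | COc1cc(ccc1O[C@H]2CO[Si](C(C)(C)C)(C(C)(C)C)O[C@H]2c3ccc(O[Si](C)(C)C(C)(C)C)c(OC)c3)[C@@H]4OC[C@@H]5[C@H]4COC5O | intermediate
21 | (1S,5S,6R)-6-Ar*-2-(phenylsulfonyl)-3,7-dioxabicyclo[3.3.0]octane, both C2 epimers | COc1cc(ccc1O[C@H]2CO[Si](C(C)(C)C)(C(C)(C)C)O[C@H]2c3ccc(O[Si](C)(C)C(C)(C)C)c(OC)c3)[C@@H]4OC[C@@H]5[C@H]4COC5S(=O)(=O)c6ccccc6 | intermediate
22 | 4-bromo-2,6-dimethoxyphenol | COc1cc(Br)cc(OC)c1O | starting material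
23 | (4-bromo-2,6-dimethoxyphenoxy)(tert-butyl)dimethylsilane | COc1cc(Br)cc(OC)c1O[Si](C)(C)C(C)(C)C | intermediate
24 | [4-(TBSO)-3,5-dimethoxyphenyl]magnesium bromide | Br[Mg]c1cc(OC)c(O[Si](C)(C)C(C)(C)C)c(OC)c1 | intermediate (not isolated)
25 | bromo[4-(TBSO)-3,5-dimethoxyphenyl]zinc | Br[Zn]c1cc(OC)c(O[Si](C)(C)C(C)(C)C)c(OC)c1 | intermediate (not isolated)
26 | (1S,2R,5S,6R)-6-Ar*-2-(4-TBSO-3,5-dimethoxyphenyl)-3,7-dioxabicyclo[3.3.0]octane | COc1cc(ccc1O[C@H]2CO[Si](C(C)(C)C)(C(C)(C)C)O[C@H]2c3ccc(O[Si](C)(C)C(C)(C)C)c(OC)c3)[C@@H]4OC[C@@H]5[C@H]4CO[C@H]5c6cc(OC)c(O[Si](C)(C)C(C)(C)C)c(OC)c6 | intermediate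
27 | (1S,2S)-2-{4-[(1S,2R,5S,6R)-2-(4-hydroxy-3,5-dimethoxyphenyl)-3,7-dioxabicyclo[3.3.0]octan-6-yl]-2-methoxyphenoxy}-1-(4-hydroxy-3-methoxyphenyl)propane-1,3-diol (CNP0255927.3) | COc1cc([C@H](O)[C@H](CO)Oc2ccc([C@@H]3OC[C@@H]4[C@H]3CO[C@H]4c3cc(OC)c(O)c(OC)c3)cc2OC)ccc1O | target

Total step count: 14. Longest linear sequence: 12 steps (steps 1–5, 7–11, 13 and 14).

Steps most likely to fail

Step 13 (key step). The sulfone may ionise sluggishly, lose sulfinate by elimination, or be attacked in part on the concave face, which would erode the exo selectivity at C7′. The fallback makes the same bond by carbonyl addition and leaves the stereocentre to a later ring closure. It sets out from lactol 20, which reacts through its open form 19 with an excess of Grignard reagent 24 (THF, −78 → 0 °C) to give the ring-opened diaryl diol F1 as a mixture at C7′. Catalytic camphor-10-sulfonic acid in CH2Cl2 at 0 °C should then ionise the p-silyloxybenzylic alcohol, and the C9 hydroxyl should close the second ring from the convex side in a stereoconvergent SN1 etherification. The fallback comes back to the route at 26.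

Step 6. Transmetalation of the vinylborate may be slow relative to its protodeboronation, or enantioface discrimination on the small, flat butenolide may be poor. The fallback replaces catalyst control by auxiliary control. It sets out from the menthol-derived butenolide (5S)-5-[(1S,2R,5S)-menthyloxy]furan-2(5H)-one F2. Copper-catalysed conjugate addition of vinylmagnesium bromide (CuBr·SMe2, Me3SiCl, THF, −78 °C) anti to the menthyloxy group should give (4R,5S)-5-(menthyloxy)-4-vinyldihydrofuran-2(3H)-one F3. Reduction with LiAlH4 (THF, 0 °C) releases menthol and gives (R)-2-vinylbutane-1,4-diol F4. Oxidative lactonisation at the less hindered carbinol (TEMPO, PhI(OAc)2, CH2Cl2, rt) then comes back to the route at 13.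

Step 11. Prolonged contact with a stoichiometric sulfinic acid may cause loss of silyl groups or ionisation at the benzylic C7–O and C7″–O bonds. The fallback builds the sulfone under neutral conditions through the sulfide. It sets out from lactol 20, which with PhSSPh and Bu3P (THF, rt; Hata thioacetalisation) should give the phenylthio acetal F5. Oxidation at sulfur with mCPBA (NaHCO3, CH2Cl2, 0 °C) comes back to the route at 21.

Further compounds
F1 | step 13 | [(2R,3S,4S)-2-Ar*-4-{hydroxy[4-(TBSO)-3,5-dimethoxyphenyl]methyl}tetrahydrofuran-3-yl]methanol, both carbinol epimers | COc1cc(ccc1O[C@H]2CO[Si](C(C)(C)C)(C(C)(C)C)O[C@H]2c3ccc(O[Si](C)(C)C(C)(C)C)c(OC)c3)[C@@H]4OC[C@@H](C(O)c5cc(OC)c(O[Si](C)(C)C(C)(C)C)c(OC)c5)[C@H]4CO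
F2 | step 6 | (5S)-5-{[(1S,2R,5S)-2-isopropyl-5-methylcyclohexyl]oxy}furan-2(5H)-one | O=C1C=C[C@@H](O[C@H]2C[C@@H](C)CC[C@@H]2C(C)C)O1
F3 | step 6 | (4R,5S)-5-{[(1S,2R,5S)-2-isopropyl-5-methylcyclohexyl]oxy}-4-vinyldihydrofuran-2(3H)-one | O=C1C[C@H](C=C)[C@@H](O[C@H]2C[C@@H](C)CC[C@@H]2C(C)C)O1
F4 | step 6 | (R)-2-vinylbutane-1,4-diol | OCC[C@H](C=C)CO
F5 | step 11 | (1S,5S,6R)-6-Ar*-2-(phenylthio)-3,7-dioxabicyclo[3.3.0]octane, both C2 epimers | COc1cc(ccc1O[C@H]2CO[Si](C(C)(C)C)(C(C)(C)C)O[C@H]2c3ccc(O[Si](C)(C)C(C)(C)C)c(OC)c3)[C@@H]4OC[C@@H]5[C@H]4COC5Sc6ccccc6
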